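**Strategy.** The route rests on cutting ring A from ring B at the C1–C10 and C4–C5 bonds (drimane numbering). Ring B (C5–C10) carries oxygen at C6, methyls at C8 and C10 and the C11 arm on C9, the carbonyl carbon between the two methyls of 2,6-dimethyl-1,4-benzoquinone. C1–C4, with the C3 oxygen and the C4 gem-dimethyl group, are the dienol silyl ether of isopropyl vinyl ketone. One catalytic enantioselective Diels–Alder reaction of these two achiral partners closes ring A, forms both bonds, creates the C10 quaternary stereocentre and leaves the C6 and C9 carbonyls distinguishable. C9 is then methylenated and hydroborated to C11, and umbelliferone is attached last.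

Key step: step 2

Assumption: locants follow the drimane skeleton (ring A = C1–C5 and C10, ring B = C5–C10, C11 on C9) without implying its natural absolute configuration, and the (S)-configured oxazaborolidine is taken, from the accepted pre-transition-state model for quinones, to give C10 as drawn; if the sense proved opposite, the mirror-image catalyst would be used with nothing else changed.

**Step 1**
Reactants: 1 4-methylpent-1-en-3-one (isopropyl vinyl ketone)
Product: 2 4-methyl-3-(triisopropylsilyloxy)penta-1,3-diene
Conditions: TIPSOTf (1.1 equiv), Et3N (1.5 equiv), Et2O, 0 °C → rt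
Reagents that add atoms: triisopropylsilyl trifluoromethanesulfonate (TIPSOTf), CC(C)[Si](OS(=O)(=O)C(F)(F)F)(C(C)C)C(C)C
Why: Soft enolisation, in which silylation of the carbonyl oxygen acidifies the isopropyl methine hydrogen, the only α-hydrogen, so that Et3N can give a single 2-silyloxydiene and no stereocentre arises.

**Step 2**
Reactants: 3 2,6-dimethyl-1,4-benzoquinone; 2 4-methyl-3-(triisopropylsilyloxy)penta-1,3-diene
Product: 4 cis-fused adduct (5S,10R)-3-(triisopropylsilyloxy)-11-nordrima-2,7-diene-6,9-dione (5-H and 10-CH3 cis)
Conditions: (S)-tetrahydro-1-(2-methylphenyl)-3,3-diphenyl-1H,3H-pyrrolo[1,2-c][1,3,2]oxazaborole (20 mol%), HNTf2 (18 mol%), 2 (2 equiv), CH2Cl2, −78 → −40 °C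
Reagents that add atoms: none
Why: The N-protonated oxazaborolidine binds the unhindered C6 carbonyl of quinone 3 through boron with the usual α-C–H···O contact, which lowers the LUMO and marks one face of one of the two homotopic C=C bonds, and the s-cis dienol ether 2 adds across that bond in a concerted, asynchronous [4+2] cycloaddition (a Mukaiyama–Michael then Michael sequence would end at the same two bonds). The closest known reaction type is the oxazaborolidinium-catalysed Diels–Alder addition of 2-silyloxybutadienes to methyl-substituted 1,4-benzoquinones. Ring A closes as a six-membered carbocycle by intermolecular cycloaddition, C1–C10 and C4–C5 forming suprafacially on the quinone, so the ring fusion is cis. C10 is set by the catalyst, which selects one enantiotopic alkene face, and C5 follows from the suprafacial addition and is reset later. The step needs orientational and enantiofacial selectivity but no site selectivity, because the two quinone alkenes are symmetry-equivalent: the orientation is secured by the diene, whose fully substituted nucleophilic CMe2 terminus cannot bond to the methyl-bearing quinone carbon and is matched with C5, the carbon β to the electron-poorer C9 carbonyl of the free quinone, whereas the enantioselection comes from the rigid catalyst–quinone complex. Because catalyst binding at the C6 carbonyl polarises the alkene in the opposite sense, the orientation rests on sterics and is the main uncertainty; the angular methyl prevents aromatisation of the adduct.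

**Step 3**
Reactants: 4 cis-fused adduct
Product: 5 (10R)-6-(tert-butyldimethylsilyloxy)-3-(triisopropylsilyloxy)-11-nordrima-2,5,7-trien-9-one
Conditions: TBSOTf (1.3 equiv), Et3N (2.5 equiv), CH2Cl2, −78 → 0 °C
Reagents that add atoms: tert-butyldimethylsilyl trifluoromethanesulfonate (TBSOTf), CC(C)(C)[Si](C)(C)OS(=O)(=O)C(F)(F)F
Why: Soft enolisation to an enol silyl ether, possible only at the C6 ketone (C5–H is its α-hydrogen, acidified by the enedione, whereas the C9 ketone lies between the quaternary C10 and the alkene carbon C8), so that kinetic α′-deprotonation masks C6, removes the C5 centre and leaves C9 as the single free carbonyl with C10 untouched.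

**Step 4**
Reactants: 5 bis(enol silyl ether) ketone; 6 methyltriphenylphosphonium bromide
Product: 8 (10S)-6-(tert-butyldimethylsilyloxy)-3-(triisopropylsilyloxy)drima-2,5,7,9(11)-tetraene, via methylenetriphenylphosphorane 7 (not isolated)
Conditions: 6 (3 equiv), KN(SiMe3)2 (2.8 equiv), toluene, 0 °C; then 5, 0 → 80 °C
Reagents that add atoms: none
Why: Wittig methylenation of a ketone that has no acidic hydrogen left, so the basic ylide can only add to the C9 carbonyl, whose shielding by C10 and the C8 methyl is met by excess reagent and heating, while the amide base leaves no alkoxide that could attack the silyl enol ethers and no stereocentre is involved.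

**Step 5**
Reactants: 8 tetraene
Product: 10 trans-fused (5S,10R)-drima-7,9(11)-diene-3,6-dione, via cis-fused C5 epimer 9 (not isolated)
Conditions: Bu4NF (2.5 equiv), AcOH (2.5 equiv), THF, 0 °C → rt; then DBU (0.2 equiv), CH2Cl2, rt
Reagents that add atoms: none
Why: Fluoride-induced cleavage of both enol silyl ethers under acetic acid buffering frees the C3 and C6 ketones without a strong acid that could protonate the exocyclic methylene and trigger a 1,2-shift with aromatisation of ring B, and any cis-fused epimer formed on protonation of C5 is equilibrated through the C6 enolate by DBU to the trans-fused dione, expected to be the more stable isomer as in the target, where C5 is likewise α to the C6 ketone.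

**Step 6**
Reactants: 10 trans-fused dione
Product: 11 (3R,5S,6S,10R)-drima-7,9(11)-diene-3,6-diol (both hydroxyls cis to the C10 methyl)
Conditions: NaBH4 (3 equiv), CeCl3·7H2O (2 equiv), MeOH, −40 → 0 °C; aq. NaHCO3
Reagents that add atoms: none
Why: Luche reduction, in which the cerium-modified borohydride reduces the C6 dienone carbonyl in 1,2-fashion from the face opposite the syn-axial C4 and C10 methyls and the C3 ketone by axial attack on the face away from the axial C4 methyl, which gives the equatorial 3-alcohol, also cis to the C10 methyl.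

**Step 7**
Reactants: 11 dienediol
Product: 13 (3R,5S,6S,9R,10S)-drim-7-ene-3,6,11-triol, via C11 organoborane 12 (not isolated)
Conditions: 9-BBN (4 equiv), THF, 0 → 60 °C; then aq. NaOH, 30% H2O2, 0 °C → rt
Reagents that add atoms: hydrogen peroxide, OO
Why: Hydroboration–oxidation, in which 9-BBN, after capping the two hydroxyls as borinates, adds to the 1,1-disubstituted exocyclic alkene with boron at C11 much faster than to the trisubstituted C7=C8 and approaches the face opposite the adjacent axial C10 methyl, so that hydrogen enters C9 on that face, C11 ends cis to the methyl (9R) and oxidation replaces boron by oxygen with retention.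

**Step 8**
Reactants: 13 triol; 14 umbelliferone (7-hydroxycoumarin)
Product: 15 7-{[(3R,5S,6S,9R,10S)-3,6-dihydroxydrim-7-en-11-yl]oxy}-2H-chromen-2-one
Conditions: PPh3 (1.5 equiv), diisopropyl azodicarboxylate (1.5 equiv), THF, 0 °C → rt
Reagents that add atoms: none
Why: Mitsunobu etherification, in which only the primary C11 alcohol forms the alkoxyphosphonium ion at a useful rate (the C3 hydroxyl is neopentylic and the axial C6 hydroxyl lies between two syn-axial methyls), the acidic phenol of 14 displaces it at the CH2 carbon without touching a stereocentre, and with C6 still an alcohol the aryloxide cannot be lost by vinylogous β-elimination.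

**Step 9**
Reactants: 15 umbelliferyl ether diol
Product: 16 ligupersin A, 7-{[(3R,5S,9R,10S)-3-hydroxy-6-oxodrim-7-en-11-yl]oxy}-2H-chromen-2-one
Conditions: activated MnO2 (30 equiv), CH2Cl2, rt
Reagents that add atoms: none
Why: Allylic oxidation with MnO2, a neutral heterogeneous oxidant that converts the allylic C6 alcohol into the enone and leaves alone the saturated, hindered C3 alcohol, the aryl ether and the enolisable C5 and C9 centres.

**Compound list**
1 | 4-methylpent-1-en-3-one (isopropyl vinyl ketone) | C=CC(=O)C(C)C | starting material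
2 | 4-methyl-3-(triisopropylsilyloxy)penta-1,3-diene | C=CC(O[Si](C(C)C)(C(C)C)C(C)C)=C(C)C | intermediate
3 | 2,6-dimethyl-1,4-benzoquinone | CC1=CC(=O)C=C(C)C1=O | starting material
4 | cis-fused (5S,10R)-3-(triisopropylsilyloxy)-11-nordrima-2,7-diene-6,9-dione | CC1=CC(=O)[C@H]2C(C)(C)C(O[Si](C(C)C)(C(C)C)C(C)C)=CC[C@@]2(C)C1=O | intermediate
5 | (10R)-6-(tert-butyldimethylsilyloxy)-3-(triisopropylsilyloxy)-11-nordrima-2,5,7-trien-9-one | CC1=CC(O[Si](C)(C)C(C)(C)C)=C2C(C)(C)C(O[Si](C(C)C)(C(C)C)C(C)C)=CC[C@@]2(C)C1=O | intermediate
6 | methyltriphenylphosphonium bromide | C[P+](c1ccccc1)(c1ccccc1)c1ccccc1.[Br-] | starting material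
7 | methylenetriphenylphosphorane | C=P(c1ccccc1)(c1ccccc1)c1ccccc1 | intermediate (not isolated)
8 | (10S)-6-(tert-butyldimethylsilyloxy)-3-(triisopropylsilyloxy)drima-2,5,7,9(11)-tetraene | CC1=CC(O[Si](C)(C)C(C)(C)C)=C2C(C)(C)C(O[Si](C(C)C)(C(C)C)C(C)C)=CC[C@@]2(C)C1=C | intermediate
9 | cis-fused (5R,10R)-drima-7,9(11)-diene-3,6-dione | CC1=CC(=O)[C@H]2C(C)(C)C(=O)CC[C@@]2(C)C1=C | intermediate (not isolated)
10 | trans-fused (5S,10R)-drima-7,9(11)-diene-3,6-dione | CC1=CC(=O)[C@@H]2C(C)(C)C(=O)CC[C@@]2(C)C1=C | intermediate
11 | (3R,5S,6S,10R)-drima-7,9(11)-diene-3,6-diol | CC1=C[C@H](O)[C@@H]2C(C)(C)[C@H](O)CC[C@@]2(C)C1=C | intermediate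
12 | C11 B-alkyl-9-borabicyclo[3.3.1]nonane derived from 11, with the C3 and C6 oxygens as 9-BBN borinates, C9 as in 13 | CC1=C[C@H](OB3C4CCCC3CCC4)[C@@H]2C(C)(C)[C@H](OB5C6CCCC5CCC6)CC[C@@]2(C)[C@@H]1CB7C8CCCC7CCC8 | intermediate (not isolated)
13 | (3R,5S,6S,9R,10S)-drim-7-ene-3,6,11-triol | CC1=C[C@H](O)[C@@H]2C(C)(C)[C@H](O)CC[C@@]2(C)[C@@H]1CO | intermediate
14 | umbelliferone (7-hydroxycoumarin) | Oc1ccc2ccc(=O)oc2c1 | starting material
15 | 7-{[(3R,5S,6S,9R,10S)-3,6-dihydroxydrim-7-en-11-yl]oxy}-2H-chromen-2-one | CC1=C[C@H](O)[C@@H]2C(C)(C)[C@H](O)CC[C@@]2(C)[C@@H]1COc1ccc2ccc(=O)oc2c1 | intermediate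
16 | ligupersin A | CC1=CC(=O)[C@@H]2C(C)(C)[C@H](O)CC[C@@]2(C)[C@@H]1COc1ccc2ccc(=O)oc2c1 | target

**Total step count:** 9
**Longest linear sequence:** 9 steps (1 → 2 → 4 → 5 → 8 → 10 → 11 → 13 → 15 → 16)

**Steps most likely to fail**

1. Step 2. The orientation of addition may reverse, because the catalyst sits on the C6 carbonyl and so makes C10, not C5, the more electrophilic alkene carbon. The twisted, terminally disubstituted diene may also stall or stop at an open-chain Mukaiyama–Michael stage, and the enantiotopic faces may be poorly discriminated. Fallback, setting out from 2 and 3: the cycloaddition is run without any Lewis acid (toluene, 80 °C, or CH2Cl2 at 12 kbar), conditions under which the polarisation of the free quinone and the steric demand of the diene call for the same orientation. This should give the racemic cis-fused adduct F1, which is resolved by preparative chromatography on a chiral stationary phase (amylose tris(3,5-dimethylphenylcarbamate)). The (5S,10R) enantiomer is 4, where the route is rejoined.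

2. Step 4. The ylide may fail to add to the doubly flanked, cross-conjugated C9 carbonyl, or the prolonged heating with base may strip an enol silyl ether. Fallback, setting out from 5: a Peterson olefination, in which the small, weakly basic Me3SiCH2Li (THF, −78 → 0 °C) adds to C9 to give the β-hydroxysilane F2 (tertiary C9 alcohol bearing CH2SiMe3, either C9 epimer). KH (THF, 0 °C → rt) then brings about syn-elimination of silanolate and returns the route to 8.

3. Step 8. The allylic C6 hydroxyl may be activated in competition (ether formation or dehydration there), or the activated C11 oxygen may be eliminated toward the 7,9(11)-diene instead of being displaced. Fallback, setting out from 11: both secondary hydroxyls are silylated first (Et3SiOTf, 2,6-lutidine, CH2Cl2, −78 → 0 °C) to the bis(triethylsilyl) ether F3. Hydroboration with 9-BBN gives the C11 organoborane F4, which is oxidised (aq. NaOH, H2O2) to the primary alcohol F5. Mitsunobu coupling of this single free hydroxyl with 14 (PPh3, diisopropyl azodicarboxylate, THF) gives the bis(triethylsilyl) umbelliferyl ether F6. Bu4NF buffered with AcOH (THF, rt) removes both silyl groups and returns the route to 15.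

**Further compounds**
F1 | step 2 | racemic cis-fused adduct (4 together with its enantiomer) | CC1=CC(=O)[C@H]2C(C)(C)C(O[Si](C(C)C)(C(C)C)C(C)C)=CC[C@@]2(C)C1=O.CC1=CC(=O)[C@@H]2C(C)(C)C(O[Si](C(C)C)(C(C)C)C(C)C)=CC[C@]2(C)C1=O
F2 | step 4 | (10R)-6-(tert-butyldimethylsilyloxy)-3-(triisopropylsilyloxy)-9-[(trimethylsilyl)methyl]-11-nordrima-2,5,7-trien-9-ol (C9 epimers) | CC1=CC(O[Si](C)(C)C(C)(C)C)=C2C(C)(C)C(O[Si](C(C)C)(C(C)C)C(C)C)=CC[C@@]2(C)C1(O)C[Si](C)(C)C
F3 | step 8 | (3R,5S,6S,10R)-3,6-bis(triethylsilyloxy)drima-7,9(11)-diene | CC1=C[C@H](O[Si](CC)(CC)CC)[C@@H]2C(C)(C)[C@H](O[Si](CC)(CC)CC)CC[C@@]2(C)C1=C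
F4 | step 8 | C11 B-alkyl-9-borabicyclo[3.3.1]nonane derived from F3 | CC1=C[C@H](O[Si](CC)(CC)CC)[C@@H]2C(C)(C)[C@H](O[Si](CC)(CC)CC)CC[C@@]2(C)[C@@H]1CB3C4CCCC3CCC4
F5 | step 8 | (3R,5S,6S,9R,10S)-3,6-bis(triethylsilyloxy)drim-7-en-11-ol | CC1=C[C@H](O[Si](CC)(CC)CC)[C@@H]2C(C)(C)[C@H](O[Si](CC)(CC)CC)CC[C@@]2(C)[C@@H]1CO
F6 | step 8 | 7-{[(3R,5S,6S,9R,10S)-3,6-bis(triethylsilyloxy)drim-7-en-11-yl]oxy}-2H-chromen-2-one | CC1=C[C@H](O[Si](CC)(CC)CC)[C@@H]2C(C)(C)[C@H](O[Si](CC)(CC)CC)CC[C@@]2(C)[C@@H]1COc1ccc2ccc(=O)oc2c1
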